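**Retrosynthetic overview**

1. The target is robinetinidol-(4β→8)-(−)-epigallocatechin 3-O-gallate: upper unit (2R,3S,4R), i.e. 2,3-trans-3,4-cis, lower unit (2R,3R). Flavan numbering of the upper unit (O1, C2, C3, C4, C4a, C5–C8, C8a) is used for all open-chain intermediates, and ring D is the benzo ring of the lower unit.
2. The last disconnection removes thirteen benzyl ethers. The key disconnection opens ring C at O1–C8a together with the C7–O bond, leading to an open-chain C2 alcohol whose ring A is a 2,4-dibromophenyl group.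
3. The enabling feature is that ring A is 5-deoxy: its only two oxygens, O1 on C8a and the phenolic oxygen on C7, flank the lone CH C8. A relay of two arynes through C8 can therefore turn C8a–Br and C7–Br into C8a–O1 (ring closure by the C2 alkoxide) and C7–OBn in one operation.
4. The interflavan C4–C8 bond is made before ring C exists, by Friedel–Crafts opening of a (2S,3R)-chalcone epoxide at C4 by C8 of octa-O-benzyl-EGCG with inversion; the electron-poor dibromophenyl group excludes a benzylic cation. This sets the 3,4-cis relation; chelation-controlled reduction at C2 then sets 2,3-trans.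
5. Order of ring formation: rings A and B arrive as arenes (2,4-dibromobenzaldehyde and a tris(benzyloxy)acetophenone), the rings of the lower unit arrive with (−)-epigallocatechin, which is benzylated on its five phenols and then galloylated on O3, and ring C is the only ring closed, last before deprotection.

Key step: step 9

Remark: (−)-epigallocatechin is taken as the commercial source of the lower unit; its two stereocentres already have the configuration of the target and are not touched. 3,4,5-Tris(benzyloxy)benzoic acid serves twice, as the galloyl donor and as the source of ring B.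

**Route**

Step 1
Reactants: 1 (−)-epigallocatechin (EGC)
Product: 2 penta-O-benzyl-EGC, (2R,3R)-5,7-bis(benzyloxy)-2-[3,4,5-tris(benzyloxy)phenyl]chroman-3-ol
Conditions: BnBr (5.5 equiv), K2CO3 (6 equiv), DMF, N2, 0 °C → rt
Reagents that add atoms: benzyl bromide, BrCc1ccccc1
Why: Williamson etherification in which K2CO3 deprotonates only the five phenols and not the secondary C3 hydroxyl, so that the aliphatic alcohol stays free for acylation and neither stereocentre is touched.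

Step 2
Reactants: 2 penta-O-benzyl-EGC; 3 3,4,5-tris(benzyloxy)benzoic acid
Product: 4 octa-O-benzyl-EGCG
Conditions: DCC (1.5 equiv), DMAP (0.3 equiv), CH2Cl2, 0 °C → rt
Reagents that add atoms: none
Why: Steglich esterification of the C3 hydroxyl through the O-acylisourea and the acylpyridinium ion; the C3–O bond is not broken, so the configuration is retained, and later steps see only ethers, one ester and one reactive arene position (C8 of ring D).

Step 3
Reactants: 3 3,4,5-tris(benzyloxy)benzoic acid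
Product: 5 1-[3,4,5-tris(benzyloxy)phenyl]ethanone
Conditions: MeLi (2.2 equiv), THF, −78 → 0 °C; then H2O (inverse quench)
Reagents that add atoms: methyllithium, [Li]C
Why: Addition of methyllithium to the lithium carboxylate stops at the dilithium gem-diolate, which collapses to the methyl ketone only on hydrolysis (carboxylic acid to methyl ketone synthesis).

Step 4
Reactants: 5 1-[3,4,5-tris(benzyloxy)phenyl]ethanone; 6 2,4-dibromobenzaldehyde
Product: 7 (E)-3-(2,4-dibromophenyl)-1-[3,4,5-tris(benzyloxy)phenyl]prop-2-en-1-one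
Conditions: NaOH (aq., cat.), EtOH/THF, rt
Reagents that add atoms: none
Why: Claisen–Schmidt (crossed aldol) condensation between the methyl ketone and a non-enolisable aldehyde, whose E1cB dehydration gives the conjugated E-enone.

Step 5
Reactants: 7 (E)-chalcone
Product: 8 [(2S,3R)-3-(2,4-dibromophenyl)oxiran-2-yl][3,4,5-tris(benzyloxy)phenyl]methanone
Conditions: poly-D-leucine, urea–H2O2, DBU, THF, rt
Reagents that add atoms: hydrogen peroxide (as urea–hydrogen peroxide), OO
Why: Juliá–Colonna epoxidation (Weitz–Scheffer addition of hydroperoxide under polyleucine control), in which the helical D-polypeptide should direct the hydroperoxide to the enone face that gives the (2S,3R)-trans-epoxide, the mirror image of the sense known for poly-L-leucine, and so fixes C3 and the leaving-group face at C4.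

Step 6
Reactants: 8 (2S,3R)-epoxy ketone; 4 octa-O-benzyl-EGCG
Product: 9 (2S,3S)-3-(2,4-dibromophenyl)-2-hydroxy-3-(octa-O-benzyl-EGCG-8-yl)-1-[3,4,5-tris(benzyloxy)phenyl]propan-1-one
Conditions: Sc(OTf)3 (20 mol %), CH2Cl2/HFIP (4:1), −20 °C → rt
Reagents that add atoms: none
Why: Friedel–Crafts alkylation by Lewis-acid-promoted epoxide opening, in which C8 of ring D (the more nucleophilic and accessible free position, as in interflavan couplings of benzylated flavan-3-ols) attacks the benzylic carbon C4 from the side opposite the epoxide oxygen (inversion, favoured because the electron-poor 2,4-dibromophenyl group denies a free benzylic cation) while C3 keeps its configuration, so that C3 and C4 emerge erythro, the future 3,4-cis relation.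

Step 7
Reactants: 9 α-hydroxy ketone
Product: 10 (2S,3S)-2-(benzyloxy)-3-(2,4-dibromophenyl)-3-(octa-O-benzyl-EGCG-8-yl)-1-[3,4,5-tris(benzyloxy)phenyl]propan-1-one
Conditions: BnBr (5 equiv), Ag2O (3 equiv), n-Bu4NI (cat.), 4 Å molecular sieves, CH2Cl2, rt, dark
Reagents that add atoms: benzyl bromide, BrCc1ccccc1
Why: Silver-oxide-promoted Williamson (Purdie) benzylation under non-basic conditions, so that C3, which is alpha to the ketone, is not epimerised, and the resulting benzyl ether masks the C3 oxygen against the later ring closure while still able to chelate.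

Step 8
Reactants: 10 α-benzyloxy ketone
Product: 11 (1R,2S,3S)-2-(benzyloxy)-3-(2,4-dibromophenyl)-3-(octa-O-benzyl-EGCG-8-yl)-1-[3,4,5-tris(benzyloxy)phenyl]propan-1-ol
Conditions: Zn(BH4)2, Et2O/CH2Cl2, −30 → 0 °C
Reagents that add atoms: none
Why: Chelation-controlled (Cram chelate) reduction in which Zn bridges the carbonyl and the C3 benzyloxy oxygen and hydride enters from the face of the C3 hydrogen, which should give the anti C2 carbinol, that is 2R and the future 2,3-trans relation, without touching the ester.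

Step 9
Reactants: 11 open-chain C2 alcohol
Product: 14 tridecabenzyl ether of the target, via bromoaryne lithium alkoxide 12 (not isolated), via chroman 7,8-aryne 13 (not isolated)
Conditions: BnOH (3 equiv), lithium 2,2,6,6-tetramethylpiperidide (5.3 equiv), THF, −78 °C, then −78 → −30 °C; AcOH, −40 °C
Reagents that add atoms: benzyl alcohol, OCc1ccccc1
Why: Proposed new method: a relay of two arynes on ring A, reasoned from three known reaction types, namely amide-base metalation of 1,3-dibromoarenes between the halogens with loss of LiBr to a 3-bromoaryne, intramolecular alkoxide–aryne cyclisation to chromans, and the tandem two-aryne sequences of 2,6-dihaloaryl anions. The hindered amide removes C8–H, the only ring A hydrogen flanked by both bromines, loss of LiBr gives aryne 12, and the tethered C2 lithium alkoxide adds to C8a in a 6-exo-dig closure that forms O1–C8a and ring C; the carbanion so placed on C8 expels the C7 bromide to give the 3-alkoxyaryne 13, which lithium benzyl oxide attacks at C7, distal to O1, and the C8 carbanion is protonated on quench. No stereocentre is created: C2 keeps its configuration because its C–O bond is never broken, and the diarylmethine C4–H, shielded by its three substituents, should be removed by the hindered amide at −78 °C far more slowly than the exposed C8–H. Three selectivities are needed: ring C from the C2 oxygen and not a five-membered ring from the C3 oxygen (secured by the C3 benzyl ether and the anionic character of the C2 oxygen), tethered and not external alkoxide at C8a (secured by intramolecularity), and each alkoxide at the aryne carbon remote from the flanking bromine or oxygen (secured by the inductive bias of 3-substituted arynes, so that loss of the two bromides in either order converges on the same product). Lithium alkoxides and the non-nucleophilic amide at or below −30 °C should leave the gallate ester intact.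

Step 10
Reactants: 14 tridecabenzyl ether of the target
Product: 15 robinetinidol-(4β→8)-(−)-epigallocatechin 3-O-gallate (target)
Conditions: H2 (1 atm), Pd(OH)2/C, THF/MeOH/H2O, rt
Reagents that add atoms: none
Why: Catalytic hydrogenolysis of all thirteen benzyl ethers (twelve aryl, one alkyl) under neutral conditions that leave the gallate ester, the interflavan bond and the five stereocentres untouched.

**Compound list**

1 | (−)-epigallocatechin, (2R,3R) | O[C@@H]1Cc2c(O)cc(O)cc2O[C@@H]1c1cc(O)c(O)c(O)c1 | starting material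
2 | penta-O-benzyl-EGC: (2R,3R)-5,7-bis(benzyloxy)-2-[3,4,5-tris(benzyloxy)phenyl]chroman-3-ol | O[C@@H]1Cc2c(OCc3ccccc3)cc(OCc3ccccc3)cc2O[C@@H]1c1cc(OCc2ccccc2)c(OCc2ccccc2)c(OCc2ccccc2)c1 | intermediate
3 | 3,4,5-tris(benzyloxy)benzoic acid | OC(=O)c1cc(OCc2ccccc2)c(OCc2ccccc2)c(OCc2ccccc2)c1 | starting material
4 | octa-O-benzyl-EGCG: (2R,3R)-5,7-bis(benzyloxy)-2-[3,4,5-tris(benzyloxy)phenyl]chroman-3-yl 3,4,5-tris(benzyloxy)benzoate | O=C(O[C@@H]1Cc2c(OCc3ccccc3)cc(OCc3ccccc3)cc2O[C@@H]1c1cc(OCc2ccccc2)c(OCc2ccccc2)c(OCc2ccccc2)c1)c1cc(OCc2ccccc2)c(OCc2ccccc2)c(OCc2ccccc2)c1 | intermediate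
5 | 1-[3,4,5-tris(benzyloxy)phenyl]ethanone | CC(=O)c1cc(OCc2ccccc2)c(OCc2ccccc2)c(OCc2ccccc2)c1 | intermediate
6 | 2,4-dibromobenzaldehyde | O=Cc1ccc(Br)cc1Br | starting material
7 | (E)-3-(2,4-dibromophenyl)-1-[3,4,5-tris(benzyloxy)phenyl]prop-2-en-1-one | O=C(/C=C/c1ccc(Br)cc1Br)c1cc(OCc2ccccc2)c(OCc2ccccc2)c(OCc2ccccc2)c1 | intermediate
8 | [(2S,3R)-3-(2,4-dibromophenyl)oxiran-2-yl][3,4,5-tris(benzyloxy)phenyl]methanone (trans-epoxide; oxirane C2 = flavan C3, oxirane C3 = flavan C4) | O=C([C@H]1O[C@@H]1c1ccc(Br)cc1Br)c1cc(OCc2ccccc2)c(OCc2ccccc2)c(OCc2ccccc2)c1 | intermediate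
9 | (2S,3S)-3-(2,4-dibromophenyl)-2-hydroxy-3-(octa-O-benzyl-EGCG-8-yl)-1-[3,4,5-tris(benzyloxy)phenyl]propan-1-one (propane C1, C2, C3 = flavan C2, C3, C4) | O=C(O[C@@H]1Cc2c(OCc3ccccc3)cc(OCc3ccccc3)c([C@@H](c3ccc(Br)cc3Br)[C@H](O)C(=O)c3cc(OCc4ccccc4)c(OCc4ccccc4)c(OCc4ccccc4)c3)c2O[C@@H]1c1cc(OCc2ccccc2)c(OCc2ccccc2)c(OCc2ccccc2)c1)c1cc(OCc2ccccc2)c(OCc2ccccc2)c(OCc2ccccc2)c1 | intermediate
10 | (2S,3S)-2-(benzyloxy)-3-(2,4-dibromophenyl)-3-(octa-O-benzyl-EGCG-8-yl)-1-[3,4,5-tris(benzyloxy)phenyl]propan-1-one | O=C(O[C@@H]1Cc2c(OCc3ccccc3)cc(OCc3ccccc3)c([C@@H](c3ccc(Br)cc3Br)[C@H](OCc3ccccc3)C(=O)c3cc(OCc4ccccc4)c(OCc4ccccc4)c(OCc4ccccc4)c3)c2O[C@@H]1c1cc(OCc2ccccc2)c(OCc2ccccc2)c(OCc2ccccc2)c1)c1cc(OCc2ccccc2)c(OCc2ccccc2)c(OCc2ccccc2)c1 | intermediate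
11 | (1R,2S,3S)-2-(benzyloxy)-3-(2,4-dibromophenyl)-3-(octa-O-benzyl-EGCG-8-yl)-1-[3,4,5-tris(benzyloxy)phenyl]propan-1-ol | O=C(O[C@@H]1Cc2c(OCc3ccccc3)cc(OCc3ccccc3)c([C@@H](c3ccc(Br)cc3Br)[C@@H]([C@H](O)c3cc(OCc4ccccc4)c(OCc4ccccc4)c(OCc4ccccc4)c3)OCc3ccccc3)c2O[C@@H]1c1cc(OCc2ccccc2)c(OCc2ccccc2)c(OCc2ccccc2)c1)c1cc(OCc2ccccc2)c(OCc2ccccc2)c(OCc2ccccc2)c1 | intermediate
12 | lithium C2 alkoxide of 11 in which the dibromophenyl ring has become the 3-bromoaryne (triple bond C8–C8a, bromine on C7) | O=C(O[C@@H]1Cc2c(OCc3ccccc3)cc(OCc3ccccc3)c([C@@H](C3=CC=C(Br)C#C3)[C@@H]([C@H](O[Li])c3cc(OCc4ccccc4)c(OCc4ccccc4)c(OCc4ccccc4)c3)OCc3ccccc3)c2O[C@@H]1c1cc(OCc2ccccc2)c(OCc2ccccc2)c(OCc2ccccc2)c1)c1cc(OCc2ccccc2)c(OCc2ccccc2)c(OCc2ccccc2)c1 | intermediate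
13 | (2R,3S,4R)-3-(benzyloxy)-2-[3,4,5-tris(benzyloxy)phenyl]-4-(octa-O-benzyl-EGCG-8-yl)-7,8-didehydrochroman (aryne C7–C8 of ring A) | O=C(O[C@@H]1Cc2c(OCc3ccccc3)cc(OCc3ccccc3)c([C@H]3C4C=CC#CC=4O[C@H](c4cc(OCc5ccccc5)c(OCc5ccccc5)c(OCc5ccccc5)c4)[C@H]3OCc3ccccc3)c2O[C@@H]1c1cc(OCc2ccccc2)c(OCc2ccccc2)c(OCc2ccccc2)c1)c1cc(OCc2ccccc2)c(OCc2ccccc2)c(OCc2ccccc2)c1 | intermediate
14 | tridecabenzyl ether of the target: (2R,3S,4R)-3,7-bis(benzyloxy)-2-[3,4,5-tris(benzyloxy)phenyl]chroman-4-yl unit bonded through C4 to C8 of octa-O-benzyl-EGCG | O=C(O[C@@H]1Cc2c(OCc3ccccc3)cc(OCc3ccccc3)c([C@H]3c4ccc(OCc5ccccc5)cc4O[C@H](c4cc(OCc5ccccc5)c(OCc5ccccc5)c(OCc5ccccc5)c4)[C@H]3OCc3ccccc3)c2O[C@@H]1c1cc(OCc2ccccc2)c(OCc2ccccc2)c(OCc2ccccc2)c1)c1cc(OCc2ccccc2)c(OCc2ccccc2)c(OCc2ccccc2)c1 | intermediate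
15 | robinetinidol-(4β→8)-(−)-epigallocatechin 3-O-gallate (CNP0269431.2) | O=C(O[C@@H]1Cc2c(O)cc(O)c([C@H]3c4ccc(O)cc4O[C@H](c4cc(O)c(O)c(O)c4)[C@H]3O)c2O[C@@H]1c1cc(O)c(O)c(O)c1)c1cc(O)c(O)c(O)c1 | target

**Step count and risks**

Total step count: 10. Longest linear sequence: 8 steps (3 → 5 → 7 → 8 → 9 → 10 → 11 → 14 → 15); the branch 1 → 2 → 4 (steps 1 and 2) joins at step 6.

Steps most likely to fail:

1. Step 9 (Proposed new method). What may go wrong: capture of the first aryne by external benzyl oxide or by the C3 ether oxygen instead of the tethered alkoxide, metalation at other positions (including the diarylmethine C4–H, which would trigger β-elimination of the C3 benzyloxy group), or acyl transfer from the gallate to an alkoxide under the strongly basic conditions. Fallback with known chemistry, setting out from 11 and coming back at 15: ring C is closed alone by a copper-catalysed Ullmann-type intramolecular O-arylation (CuI, 3,4,7,8-tetramethyl-1,10-phenanthroline, Cs2CO3, toluene, 110 °C), which should give the 7-bromoflavan dimer F1. Miyaura borylation (B2pin2, Pd(dppf)Cl2, KOAc, 1,4-dioxane, 85 °C) should then give the pinacol boronate F2, and oxidation (NaBO3·4H2O, THF/H2O, rt) the 7-phenol F3. Hydrogenolysis of F3 under the conditions of step 10 gives 15.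

2. Step 6. What may go wrong: sluggish opening of the electron-poor epoxide by the bulky arene, with competing rearrangement of the Lewis-acid-activated epoxy ketone or attack through C6 of ring D. Fallback setting out from 8 and coming back at 11, in which the acyl group is removed before the C–C bond is made: Zn(BH4)2 reduction (Et2O, −20 °C, chelation between the carbonyl and epoxide oxygens) should give the erythro epoxy alcohol F4, and silylation (i-Pr3SiOTf, 2,6-lutidine, CH2Cl2) its triisopropylsilyl ether F5. Friedel–Crafts opening with 4 (BF3·OEt2, CH2Cl2, −78 → −40 °C) should give the C3 alcohol F6 with the same inversion at C4. Neutral benzylation (2-benzyloxy-1-methylpyridinium triflate, MgO, PhCF3, 85 °C), chosen to avoid silyl migration and ester cleavage, gives the benzyl ether F7, and desilylation (n-Bu4NF, THF) gives 11.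

3. Step 7. What may go wrong: incomplete alkylation of the congested secondary hydroxyl, or epimerisation at C3 alpha to the ketone on prolonged exposure. Fallback setting out from 9 and coming back at 15, with a smaller and more reactive alkylating agent: methoxymethylation (MeOCH2Cl, i-Pr2NEt, n-Bu4NI, CH2Cl2, 40 °C) should give the methoxymethyl ether F8, which still chelates. Zn(BH4)2 reduction under the conditions of step 8 should give the anti alcohol F9, and the conditions of step 9 the cyclised dodecabenzyl methoxymethyl ether F10. Acid methanolysis (HCl, MeOH/THF, 40 °C), which the 5-deoxy interflavan bond should tolerate, frees the C3 hydroxyl to give the dodecabenzyl ether F11, and hydrogenolysis under the conditions of step 10 gives 15.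

Further compounds

F1 | step 9 | (2R,3S,4R)-3-(benzyloxy)-7-bromo-2-[3,4,5-tris(benzyloxy)phenyl]-4-(octa-O-benzyl-EGCG-8-yl)chroman | O=C(O[C@@H]1Cc2c(OCc3ccccc3)cc(OCc3ccccc3)c([C@H]3c4ccc(Br)cc4O[C@H](c4cc(OCc5ccccc5)c(OCc5ccccc5)c(OCc5ccccc5)c4)[C@H]3OCc3ccccc3)c2O[C@@H]1c1cc(OCc2ccccc2)c(OCc2ccccc2)c(OCc2ccccc2)c1)c1cc(OCc2ccccc2)c(OCc2ccccc2)c(OCc2ccccc2)c1
F2 | step 9 | 7-(pinacolatoboryl) analogue of F1 | O=C(O[C@@H]1Cc2c(OCc3ccccc3)cc(OCc3ccccc3)c([C@H]3c4ccc(B5OC(C)(C)C(C)(C)O5)cc4O[C@H](c4cc(OCc5ccccc5)c(OCc5ccccc5)c(OCc5ccccc5)c4)[C@H]3OCc3ccccc3)c2O[C@@H]1c1cc(OCc2ccccc2)c(OCc2ccccc2)c(OCc2ccccc2)c1)c1cc(OCc2ccccc2)c(OCc2ccccc2)c(OCc2ccccc2)c1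
F3 | step 9 | 7-hydroxy analogue of F1 (dodecabenzyl ether of the target with free 7-OH of the upper unit) | O=C(O[C@@H]1Cc2c(OCc3ccccc3)cc(OCc3ccccc3)c([C@H]3c4ccc(O)cc4O[C@H](c4cc(OCc5ccccc5)c(OCc5ccccc5)c(OCc5ccccc5)c4)[C@H]3OCc3ccccc3)c2O[C@@H]1c1cc(OCc2ccccc2)c(OCc2ccccc2)c(OCc2ccccc2)c1)c1cc(OCc2ccccc2)c(OCc2ccccc2)c(OCc2ccccc2)c1
F4 | step 6 | (R)-[(2R,3R)-3-(2,4-dibromophenyl)oxiran-2-yl][3,4,5-tris(benzyloxy)phenyl]methanol (erythro epoxy alcohol) | O[C@@H]([C@H]1O[C@@H]1c1ccc(Br)cc1Br)c1cc(OCc2ccccc2)c(OCc2ccccc2)c(OCc2ccccc2)c1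
F5 | step 6 | triisopropylsilyl ether of F4 | CC(C)[Si](C(C)C)(C(C)C)O[C@@H]([C@H]1O[C@@H]1c1ccc(Br)cc1Br)c1cc(OCc2ccccc2)c(OCc2ccccc2)c(OCc2ccccc2)c1
F6 | step 6 | (1R,2S,3S)-3-(2,4-dibromophenyl)-3-(octa-O-benzyl-EGCG-8-yl)-1-[3,4,5-tris(benzyloxy)phenyl]-1-(triisopropylsilyloxy)propan-2-ol | O=C(O[C@@H]1Cc2c(OCc3ccccc3)cc(OCc3ccccc3)c([C@@H](c3ccc(Br)cc3Br)[C@@H]([C@H](O[Si](C(C)C)(C(C)C)C(C)C)c3cc(OCc4ccccc4)c(OCc4ccccc4)c(OCc4ccccc4)c3)O)c2O[C@@H]1c1cc(OCc2ccccc2)c(OCc2ccccc2)c(OCc2ccccc2)c1)c1cc(OCc2ccccc2)c(OCc2ccccc2)c(OCc2ccccc2)c1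
F7 | step 6 | 2-O-benzyl ether of F6 (triisopropylsilyl ether of 11) | O=C(O[C@@H]1Cc2c(OCc3ccccc3)cc(OCc3ccccc3)c([C@@H](c3ccc(Br)cc3Br)[C@@H]([C@H](O[Si](C(C)C)(C(C)C)C(C)C)c3cc(OCc4ccccc4)c(OCc4ccccc4)c(OCc4ccccc4)c3)OCc3ccccc3)c2O[C@@H]1c1cc(OCc2ccccc2)c(OCc2ccccc2)c(OCc2ccccc2)c1)c1cc(OCc2ccccc2)c(OCc2ccccc2)c(OCc2ccccc2)c1
F8 | step 7 | (2S,3S)-3-(2,4-dibromophenyl)-2-(methoxymethoxy)-3-(octa-O-benzyl-EGCG-8-yl)-1-[3,4,5-tris(benzyloxy)phenyl]propan-1-one | O=C(O[C@@H]1Cc2c(OCc3ccccc3)cc(OCc3ccccc3)c([C@@H](c3ccc(Br)cc3Br)[C@H](OCOC)C(=O)c3cc(OCc4ccccc4)c(OCc4ccccc4)c(OCc4ccccc4)c3)c2O[C@@H]1c1cc(OCc2ccccc2)c(OCc2ccccc2)c(OCc2ccccc2)c1)c1cc(OCc2ccccc2)c(OCc2ccccc2)c(OCc2ccccc2)c1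
F9 | step 7 | (1R,2S,3S)-3-(2,4-dibromophenyl)-2-(methoxymethoxy)-3-(octa-O-benzyl-EGCG-8-yl)-1-[3,4,5-tris(benzyloxy)phenyl]propan-1-ol | O=C(O[C@@H]1Cc2c(OCc3ccccc3)cc(OCc3ccccc3)c([C@@H](c3ccc(Br)cc3Br)[C@@H]([C@H](O)c3cc(OCc4ccccc4)c(OCc4ccccc4)c(OCc4ccccc4)c3)OCOC)c2O[C@@H]1c1cc(OCc2ccccc2)c(OCc2ccccc2)c(OCc2ccccc2)c1)c1cc(OCc2ccccc2)c(OCc2ccccc2)c(OCc2ccccc2)c1
F10 | step 7 | analogue of 14 with a methoxymethyl ether in place of the benzyl ether on C3 of the upper unit | O=C(O[C@@H]1Cc2c(OCc3ccccc3)cc(OCc3ccccc3)c([C@H]3c4ccc(OCc5ccccc5)cc4O[C@H](c4cc(OCc5ccccc5)c(OCc5ccccc5)c(OCc5ccccc5)c4)[C@H]3OCOC)c2O[C@@H]1c1cc(OCc2ccccc2)c(OCc2ccccc2)c(OCc2ccccc2)c1)c1cc(OCc2ccccc2)c(OCc2ccccc2)c(OCc2ccccc2)c1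
F11 | step 7 | analogue of 14 with a free hydroxyl on C3 of the upper unit (dodecabenzyl ether of the target) | O=C(O[C@@H]1Cc2c(OCc3ccccc3)cc(OCc3ccccc3)c([C@H]3c4ccc(OCc5ccccc5)cc4O[C@H](c4cc(OCc5ccccc5)c(OCc5ccccc5)c(OCc5ccccc5)c4)[C@H]3O)c2O[C@@H]1c1cc(OCc2ccccc2)c(OCc2ccccc2)c(OCc2ccccc2)c1)c1cc(OCc2ccccc2)c(OCc2ccccc2)c(OCc2ccccc2)c1
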